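## The problem

Glycyrrhizaisoflavone C is a 7-hydroxyisoflavone (rings A and C) whose C3 carries ring B, and ring B is fused to a 2,2-dimethyldihydropyran (ring D). The two bicyclic halves are joined only by the C3–C1' bond, which sits between two ortho oxygen substituents and is therefore hindered. Ring B is pentasubstituted: C1' bears the chromone, C2' a methoxyl, C3' the CH2 of ring D, C4' the ether oxygen of ring D, C5' a hydrogen and C6' a free hydroxyl. Its three meta oxygens are thus in three different states, and on a preformed phloroglucinol they would have to be told apart while carbon is introduced selectively at C1' and C3'. The molecule has no stereocentre, so the whole problem is regiochemical. The sensitive groups are the chromone (C2 is attacked by hydroxide, alkoxide and amines, and C2=C3 can be hydrogenated), the electron-rich ring B (ozone and strong electrophiles) and any free C6' hydroxyl next to a two-carbon chain on C1', which closes to a benzofuran. The feature that opens the key step is the order of substituents around ring B. The C6' oxygen, the C1'/C2' pair (carbon substituent next to methoxyl) and the C3'–C4'–C5' triad map onto a ketene carbonyl, the two carbons of a polarised methoxyalkyne, and C2–C3–C4 of a cyclobutenone. Because C3' and C4' carry the CH2 and the oxygen of ring D, that cyclobutenone is a ring-fused vinylogous ester in which ring D already exists.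

## Retrosynthesis

Target 28 is traced to its C6' benzyl ether 27. Only the O–benzyl bond is cut. The benzyl group is needed from the moment a two-carbon chain stands on C1', and it is removed last by hydrogenolysis, which leaves the methyl ether and ring D alone. The forward step must spare the chromone C2=C3 bond.

In 27 the O1–C2 bond of ring C is cut, leading to the ortho-hydroxyaryl enaminone 26, which is the bis-deacetylated form of 25. This is the closing step of the classical enaminone isoflavone synthesis. An ortho-fluoroaryl ketone closed by nucleophilic aromatic substitution was weighed for the same bond. It was set aside because the para oxygen deactivates that ring and the hydroxymethylene ketone it requires is prone to deformylation. The forward reaction only has to unmask the ortho phenol while the ring B phenol stays protected, so that the six-membered closure cannot be rivalled by benzofuran formation.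

Enaminone 25 is cut at C3–C4 into acid chloride 23 and the enamine 24 of arylacetaldehyde 20. The neighbouring cut, C3–C1' by cross-coupling, would need a metal or halogen placed selectively at C1' between two oxygens. The chosen cut instead uses a carbon chain that the key step delivers at C1' without any aromatic substitution. The cut separates rings A/C from rings B/D. It asks for C-acylation of an enamine at a carbon flanked by two ortho oxygens, which is the least comfortable step of the endgame and has its own fallback. Acid chloride 23 comes from acid 22 and this from commercial 2,4-dihydroxybenzoic acid 21.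

Aldehyde 20 is the oxidative-cleavage product of allylarene 19, the benzyl ether of phenol 18. The allyl group is a masked acetaldehyde: its CH2 becomes C3 and its CH becomes C2 of the chromone. An oxidant that leaves the electron-rich ring alone is required.

Phenol 18 is cut at C6'–C1', C2'–C3' and C5'–C6' into cyclobutenone 13 and ynol ether 4. Against stepwise substitution of a preformed 1,3,5-trioxygenated benzene, this cut installs all five substituents of ring B in one operation. Each oxygen is in its final state: methyl ether from 4, ring D ether from 13, free phenol from the ketene carbonyl. The forward reaction runs through vinylketene 14, spiro cyclobutenone 15, dienylketene 16 and dienone 17. It demands that the vinylogous ester 13 opens thermally and that 4 adds to 14 with its oxygen-free carbon on the ketene carbon. The precursors are a C9 bicycle and a C6 enyne, both achiral and free of protecting groups.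

Cyclobutenone 13 is cut at the O–CMe2 bond to the enol 12 of a 2-prenylcyclobutane-1,3-dione. The two enol oxygens of 12 are equivalent, so ring D can close in only one way. Enol 12 is the hydrolysis product of vinylogous ester 11. The four-membered ring of 11 is cut into ynol ether 8 and ketene 10, the latter made in the flask from acetyl chloride 9. Ynol ether 8 is cut at its propargylic C–C bond into lithium ethoxyacetylide 7 (from ethoxyacetylene 5) and prenyl bromide 6. Each forward step is a standard reaction of ynol ethers or vinylogous esters.

Ynol ether 4 is cut at its propargylic C–C bond into lithium methoxyacetylide 3 and allyl bromide 2. Acetylide 3 is generated from chloroacetaldehyde dimethyl acetal 1 by elimination. The methyl ether is chosen because it is the group the target needs and because, unlike an ethyl ynol ether, it cannot fragment to a ketene on heating.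

## Roads not taken

Alternative 1: Ring B is made by isomerising a pyrone. The cut is the C5'–C6' bond, and the precursor is 3-allyl-4-methoxy-6-methyl-5-prenyl-2-pyrone A2. In the forward key step a methoxide base opens A2 to a methoxy keto enoate, and further base drives a Claisen condensation of the methyl ketone carbon onto the ester. This gives 4-allyl-5-methoxy-6-prenylbenzene-1,3-diol A1, which would meet the chosen route at 18 after acid closure of ring D.

- Merits: ionic chemistry on cheap material (triacetic acid lactone A3), no strained ring, no ynol ether, easy to scale. In robustness of reagents this road is better than the chosen one.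
- Weak points: A2 needs carbon at both C3 and C5 of the pyrone. C3 of A3 is nucleophilic, but C5 of a 4-methoxypyrone is not, so several extra steps or a de novo pyrone synthesis are needed. In the opened intermediate the most acidic position is the doubly activated CH bearing the prenyl group, not the methyl group that must attack. The electrophile is a deactivated β-methoxyacrylate, and reclosure to the pyrone competes. A1 carries two free phenols, and ring D must then be closed by acid beside an allyl group that can cyclise onto its own neighbouring phenol.
- Comparison: the chosen plan has ring D in place before ring B exists, liberates a single phenol, and fixes regiochemistry by the polarity of a cycloaddition, not by an enolate equilibrium.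

Alternative 2: Ring D is made last on a complete isoflavone with a symmetric ring B. The cut is the C3'–C bond and the O–CMe2 bond of ring D. In the forward key step the aryl 1,1-dimethylpropargyl ether A5 is heated. Claisen rearrangement to C3', hydrogen shift and oxa-electrocyclisation give the chromene A4, 7-(benzyloxy)-3-[5,7-bis(benzyloxy)-2,2-dimethyl-2H-chromen-6-yl]-4H-chromen-4-one. Hydrogenation would then saturate the chromene and remove the benzyl groups together.

- Merits: the isoflavone core is assembled early by a Suzuki coupling, which is better precedented for the hindered C3–C1' bond than the enamine acylation used here. The propargyl Claisen cascade is reliable, and the symmetry of ring B removes any regiochemical question in it. In convergence and in precedent of the single steps this road is ahead.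
- Weak points: the same symmetry leaves the C2' and C6' oxygens of A4 as identical benzyl ethers. After deprotection the phenol to be methylated (C2', flanked by C1' and C3') is the most hindered of three and not the most acidic. Installing the methyl group earlier destroys the symmetry and lets the Claisen step go to either ortho position.
- Comparison: the chosen plan has the methoxy, hydroxy and ether oxygens differentiated by construction.

Alternative 3: Ring D is closed by a hetero-Diels–Alder reaction. The cut is the CH2–CH2 bond and the O–CMe2 bond. In the forward key step the Mannich base A7 is heated and expels its amine. The resulting ortho-quinone methide adds isobutene A8 to give the chroman A6, 7-(benzyloxy)-3-[5,7-bis(benzyloxy)-2,2-dimethylchroman-6-yl]-4H-chromen-4-one.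

- Merits: two bonds form in one step, ring D arrives at the right oxidation level without a hydrogenation, and the Mannich reaction on a symmetric ring B is unambiguous. After the core is assembled it needs fewer steps than the chosen endgame.
- Weak points: A8 is a gas and an unactivated partner, so pressure and high temperature are needed. The quinone methide can oligomerise or be recaptured by the liberated secondary amine, and that amine is a nucleophile towards chromone C2 and can open ring C. A6 has the same undifferentiated C2'/C6' benzyl ethers as A4.
- Comparison: the chosen plan places the methyl ether unambiguously and never exposes the chromone to an amine at high temperature.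

Key step: step 6

Assumption: the target is achiral; the double-bond geometry of 24, 25 and 26 is written as E but is inconsequential, because it is lost when ring C closes.

## Route

Step 1
Reactants: 1 chloroacetaldehyde dimethyl acetal (2-chloro-1,1-dimethoxyethane); 2 allyl bromide (3-bromoprop-1-ene)
Product: 4 1-methoxypent-4-en-1-yne, via lithium methoxyacetylide 3 (not isolated)
Conditions: LiNEt2 (3.1 equiv, from Et2NH and n-BuLi), THF, 0 °C; then 2, DMPU, −78 °C to rt
Reagents that add atoms: none
Why: Two base-induced eliminations (HCl, then methanol) and a deprotonation turn the chloroacetal into the lithium alkoxyacetylide, a standard in-flask route to such acetylides; SN2 alkylation with the allylic bromide should give the skipped enyne, and the methyl ynol ether cannot undergo retro-ene loss of an alkene on later heating.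

Step 2
Reactants: 5 ethoxyacetylene (ethoxyethyne); 6 prenyl bromide (1-bromo-3-methylbut-2-ene)
Product: 8 1-ethoxy-5-methylhex-4-en-1-yne, via lithium ethoxyacetylide 7 (not isolated)
Conditions: n-BuLi, THF, −78 °C; then 6, DMPU, −78 °C to rt
Reagents that add atoms: none
Why: Acetylide alkylation: deprotonation of the terminal ynol ether and SN2 attack at the primary carbon of the allylic bromide; the ethyl group only carries the oxygen until step 4.

Step 3
Reactants: 8 1-ethoxy-5-methylhex-4-en-1-yne; 9 acetyl chloride
Product: 11 3-ethoxy-2-(3-methylbut-2-en-1-yl)cyclobut-2-en-1-one, via ketene 10 (not isolated)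
Conditions: Et3N, Et2O, slow addition of 9, 0 °C to rt
Reagents that add atoms: none
Why: Ketene–alkyne [2+2] cycloaddition, the standard entry to 3-alkoxycyclobutenones; Et3N dehydrochlorinates 9 to ketene 10, whose carbonyl carbon is attacked by the oxygen-free carbon of the ynol ether, so the carbonyl ends up next to the prenyl-bearing carbon and the ethoxy group at C3, and the ynol ether is far more reactive towards the ketene than the trisubstituted alkene.

Step 4
Reactants: 11 3-ethoxy-2-(3-methylbut-2-en-1-yl)cyclobut-2-en-1-one
Product: 12 3-hydroxy-2-(3-methylbut-2-en-1-yl)cyclobut-2-en-1-one (enol form of 2-prenylcyclobutane-1,3-dione)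
Conditions: 1 M HCl, THF, 0 °C to rt
Reagents that add atoms: water, O
Why: Hydrolysis of a vinylogous ester by addition of water at C3 and loss of ethanol; 2-alkylcyclobutane-1,3-diones exist as the acidic enol, and dilute acid at room temperature should leave the trisubstituted alkene untouched.

Step 5
Reactants: 12 3-hydroxy-2-(3-methylbut-2-en-1-yl)cyclobut-2-en-1-one
Product: 13 3,3-dimethyl-2-oxabicyclo[4.2.0]oct-1(6)-en-7-one
Conditions: Amberlyst-15 (sulfonic acid resin), CH2Cl2, rt
Reagents that add atoms: none
Why: Acid-catalysed Markovnikov hydroalkoxylation: protonation of the prenyl alkene gives the tertiary cation, which the enol oxygen captures in a six-membered closure, as 2-prenyl-1,3-diketones and ortho-prenylphenols do; the two enol oxygens of 12 are equivalent so only one product can form, and a dry acid resin avoids nucleophiles that would open the strained ring.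

Step 6
Reactants: 13 3,3-dimethyl-2-oxabicyclo[4.2.0]oct-1(6)-en-7-one; 4 1-methoxypent-4-en-1-yne
Product: 18 6-allyl-5-methoxy-2,2-dimethylchroman-7-ol, via vinylketene 14 (not isolated), via spiro cyclobutenone adduct 15 (not isolated), via dienylketene 16 (not isolated), via cyclohexadienone 17 (not isolated)
Conditions: 4 (1.5 equiv), toluene, 110 °C, sealed tube, argon; then K2CO3, MeOH, rt (work-up, cleaves any aryl ester formed from 18 and 14)
Reagents that add atoms: none
Why: Danheiser benzannulation: thermal conrotatory four-electron opening of 13 gives vinylketene 14, and the oxygen-free carbon of ynol ether 4 attacks the ketene carbon, so that [2+2] cycloaddition forms C6'–C1' and C2'–C3' in spiro cyclobutenone 15. Reversible four-electron opening of 15 gives dienylketene 16, and disrotatory six-electron electrocyclisation forms C5'–C6' and closes ring B as dienone 17, which tautomerises to phenol 18. The closest known reaction is the thermal benzannulation of cyclobutenones with alkoxy- and siloxyalkynes to resorcinol monoethers; the ring-fused 3-alkoxy substrate adds the third oxygen. No stereocentre is formed. The step needs the regiochemistry of the ketene–alkyne addition, which the polarisation of the ynol ether secures (methoxyl at C2', allyl at C1'), and chemoselectivity for the alkyne over the allyl alkene, which the far higher nucleophilicity of the ynol ether secures. Only the isomer of 16 with the ketene carbon syn to the methylidene carbon can cyclise; the other returns to 15, and ring D holds the diene s-cis. Relief of ring strain and aromatisation drive the sequence, and the vinylogous-ester stabilisation of 13 is the reason for running at 110 °C instead of the usual 80 °C.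

Step 7
Reactants: 18 6-allyl-5-methoxy-2,2-dimethylchroman-7-ol
Product: 19 7-(benzyloxy)-5-methoxy-2,2-dimethyl-6-(prop-2-en-1-yl)-3,4-dihydro-2H-chromene
Conditions: BnBr, K2CO3, DMF, rt
Reagents that add atoms: benzyl bromide, BrCc1ccccc1
Why: Williamson ether synthesis; the benzyl group masks the phenol that would otherwise close onto the acetaldehyde chain of step 8 (hemiacetal, then benzofuran), and it is removed at the end under neutral conditions.

Step 8
Reactants: 19 7-(benzyloxy)-5-methoxy-2,2-dimethyl-6-(prop-2-en-1-yl)-3,4-dihydro-2H-chromene
Product: 20 2-[7-(benzyloxy)-5-methoxy-2,2-dimethyl-3,4-dihydro-2H-chromen-6-yl]acetaldehyde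
Conditions: OsO4 (2 mol %), NaIO4 (4 equiv), 2,6-lutidine, dioxane–H2O 3:1, rt; crude product used at once
Reagents that add atoms: sodium periodate (terminal oxidant, its oxygen reaches the aldehyde through OsO4), [Na+].[O-]I(=O)(=O)=O; OsO4 (catalytic oxygen carrier), O=[Os](=O)(=O)=O
Why: Lemieux–Johnson oxidation (catalytic dihydroxylation and periodate cleavage in one flask) converts the terminal alkene into the arylacetaldehyde; it is preferred to ozonolysis because the trioxygenated ring is itself ozone-sensitive, and 2,6-lutidine suppresses over-oxidation.

Step 9
Reactants: 21 2,4-dihydroxybenzoic acid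
Product: 22 2,4-diacetoxybenzoic acid
Conditions: Ac2O, pyridine, DMAP (cat.), 0 °C to rt; aqueous HCl work-up
Reagents that add atoms: acetic anhydride, CC(=O)OC(C)=O
Why: Acetylation of both phenols by acyl transfer; any mixed anhydride at the carboxyl group is hydrolysed in the acidic work-up, as in the preparation of O-acetylsalicylic acid.

Step 10
Reactants: 22 2,4-diacetoxybenzoic acid
Product: 23 2,4-diacetoxybenzoyl chloride
Conditions: (COCl)2, DMF (cat.), CH2Cl2, 0 °C to rt
Reagents that add atoms: oxalyl chloride, ClC(=O)C(=O)Cl
Why: Acid chloride formation through the chloroiminium species from oxalyl chloride and DMF; aryl acetates are inert to it, and ortho-acetoxybenzoyl chlorides are stable acylating agents.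

Step 11
Reactants: 20 2-[7-(benzyloxy)-5-methoxy-2,2-dimethyl-3,4-dihydro-2H-chromen-6-yl]acetaldehyde; 23 2,4-diacetoxybenzoyl chloride
Product: 25 4-[(2E)-2-[7-(benzyloxy)-5-methoxy-2,2-dimethyl-3,4-dihydro-2H-chromen-6-yl]-3-(morpholin-4-yl)prop-2-enoyl]-1,3-phenylene diacetate, via morpholine enamine 24 (not isolated)
Conditions: morpholine (1.05 equiv), 4 Å MS, toluene, rt; then Et3N, 23 (1.2 equiv), 0 to 60 °C
Reagents that add atoms: morpholine, C1COCCN1
Why: Stork enamine acylation: condensation of 20 with the secondary amine gives the conjugated enamine 24, which is C-acylated at the aryl-bearing carbon by 23, and Et3N deprotonates the iminium ion to the push–pull enaminone 25, the same intermediate type that deoxybenzoins give with formamide acetals; the acid chloride is far more electrophilic than the two aryl acetates.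

Step 12
Reactants: 25 4-[(2E)-2-[7-(benzyloxy)-5-methoxy-2,2-dimethyl-3,4-dihydro-2H-chromen-6-yl]-3-(morpholin-4-yl)prop-2-enoyl]-1,3-phenylene diacetate
Product: 27 3-[7-(benzyloxy)-5-methoxy-2,2-dimethyl-3,4-dihydro-2H-chromen-6-yl]-7-hydroxy-4H-chromen-4-one, via dihydroxyphenyl enaminone 26 (not isolated)
Conditions: HCl (1.25 M in MeOH), 50 °C
Reagents that add atoms: none
Why: Acid-catalysed transesterification removes both aryl acetates, and the freed ortho phenol of 26 adds to the enaminone β-carbon and expels the amine (six-membered addition–elimination), the ring-closing step of the enaminone isoflavone synthesis; benzyl ether, methyl ether and ring D are stable to methanolic HCl, and the ring B oxygen stays benzylated so that no benzofuran can form.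

Step 13
Reactants: 27 3-[7-(benzyloxy)-5-methoxy-2,2-dimethyl-3,4-dihydro-2H-chromen-6-yl]-7-hydroxy-4H-chromen-4-one
Product: 28 glycyrrhizaisoflavone C, 7-hydroxy-3-(7-hydroxy-5-methoxy-2,2-dimethyl-3,4-dihydro-2H-chromen-6-yl)-4H-chromen-4-one
Conditions: H2 (1 atm), Pd/C (10% palladium on carbon), EtOAc–MeOH, rt, stopped after one equivalent of H2
Reagents that add atoms: none
Why: Hydrogenolysis of the aryl benzyl ether; the chromone C2=C3 bond is a vinylogous ester flanked by two aryl rings and is reduced much more slowly, so stopping after one equivalent of hydrogen should leave it intact.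

## Compound list

1 | chloroacetaldehyde dimethyl acetal (2-chloro-1,1-dimethoxyethane) | COC(CCl)OC | starting material
2 | allyl bromide (3-bromoprop-1-ene) | C=CCBr | starting material
3 | lithium methoxyacetylide | [Li]C#COC | intermediate (not isolated)
4 | 1-methoxypent-4-en-1-yne | COC#CCC=C | intermediate
5 | ethoxyacetylene (ethoxyethyne) | CCOC#C | starting material
6 | prenyl bromide (1-bromo-3-methylbut-2-ene) | CC(C)=CCBr | starting material
7 | lithium ethoxyacetylide | [Li]C#COCC | intermediate (not isolated)
8 | 1-ethoxy-5-methylhex-4-en-1-yne | CCOC#CCC=C(C)C | intermediate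
9 | acetyl chloride | CC(=O)Cl | starting material
10 | ketene (ethenone) | C=C=O | intermediate (not isolated)
11 | 3-ethoxy-2-(3-methylbut-2-en-1-yl)cyclobut-2-en-1-one | CCOC1=C(CC=C(C)C)C(=O)C1 | intermediate
12 | 3-hydroxy-2-(3-methylbut-2-en-1-yl)cyclobut-2-en-1-one | OC1=C(CC=C(C)C)C(=O)C1 | intermediate
13 | 3,3-dimethyl-2-oxabicyclo[4.2.0]oct-1(6)-en-7-one | CC1(C)CCC2=C(CC2=O)O1 | intermediate
14 | 2-(6,6-dimethyl-2-methylideneoxan-3-ylidene)ethen-1-one (vinylketene) | O=C=C1CCC(C)(C)OC1=C | intermediate (not isolated)
15 | 3-methoxy-7,7-dimethyl-5-methylidene-2-(prop-2-en-1-yl)-6-oxaspiro[3.5]non-2-en-1-one | O=C1C(CC=C)=C(OC)C12CCC(C)(C)OC2=C | intermediate (not isolated)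
16 | (E)-3-(6,6-dimethyl-2-methylideneoxan-3-ylidene)-3-methoxy-2-(prop-2-en-1-yl)prop-1-en-1-one (dienylketene, ketene carbon syn to the methylidene-bearing ring carbon) | O=C=C(CC=C)/C(OC)=C1/CCC(C)(C)OC1=C | intermediate (not isolated)
17 | 5-methoxy-2,2-dimethyl-6-(prop-2-en-1-yl)-3,4-dihydro-2H-chromen-7(8H)-one | O=C1CC2=C(CCC(C)(C)O2)C(OC)=C1CC=C | intermediate (not isolated)
18 | 6-allyl-5-methoxy-2,2-dimethylchroman-7-ol (5-methoxy-2,2-dimethyl-6-(prop-2-en-1-yl)-3,4-dihydro-2H-chromen-7-ol) | C=CCc1c(O)cc2OC(C)(C)CCc2c1OC | intermediate
19 | 7-(benzyloxy)-5-methoxy-2,2-dimethyl-6-(prop-2-en-1-yl)-3,4-dihydro-2H-chromene | C=CCc1c(OCc2ccccc2)cc2OC(C)(C)CCc2c1OC | intermediate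
20 | 2-[7-(benzyloxy)-5-methoxy-2,2-dimethyl-3,4-dihydro-2H-chromen-6-yl]acetaldehyde | O=CCc1c(OCc2ccccc2)cc2OC(C)(C)CCc2c1OC | intermediate
21 | 2,4-dihydroxybenzoic acid | OC(=O)c1ccc(O)cc1O | starting material
22 | 2,4-diacetoxybenzoic acid | CC(=O)Oc1ccc(C(=O)O)c(OC(C)=O)c1 | intermediate
23 | 2,4-diacetoxybenzoyl chloride | CC(=O)Oc1ccc(C(=O)Cl)c(OC(C)=O)c1 | intermediate
24 | 4-[(E)-2-[7-(benzyloxy)-5-methoxy-2,2-dimethyl-3,4-dihydro-2H-chromen-6-yl]ethenyl]morpholine | O1CCN(CC1)/C=C/c1c(OC)c2CCC(C)(C)Oc2cc1OCc1ccccc1 | intermediate (not isolated)
25 | 4-[(2E)-2-[7-(benzyloxy)-5-methoxy-2,2-dimethyl-3,4-dihydro-2H-chromen-6-yl]-3-(morpholin-4-yl)prop-2-enoyl]-1,3-phenylene diacetate | O=C(c1ccc(OC(C)=O)cc1OC(C)=O)/C(=C/N1CCOCC1)c1c(OC)c2CCC(C)(C)Oc2cc1OCc1ccccc1 | intermediate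
26 | (2E)-2-[7-(benzyloxy)-5-methoxy-2,2-dimethyl-3,4-dihydro-2H-chromen-6-yl]-1-(2,4-dihydroxyphenyl)-3-(morpholin-4-yl)prop-2-en-1-one | O=C(c1ccc(O)cc1O)/C(=C/N1CCOCC1)c1c(OC)c2CCC(C)(C)Oc2cc1OCc1ccccc1 | intermediate (not isolated)
27 | 3-[7-(benzyloxy)-5-methoxy-2,2-dimethyl-3,4-dihydro-2H-chromen-6-yl]-7-hydroxy-4H-chromen-4-one | O=c1c(-c2c(OC)c3CCC(C)(C)Oc3cc2OCc2ccccc2)coc2cc(O)ccc12 | intermediate
28 | glycyrrhizaisoflavone C, 7-hydroxy-3-(7-hydroxy-5-methoxy-2,2-dimethyl-3,4-dihydro-2H-chromen-6-yl)-4H-chromen-4-one | COc1c2c(cc(O)c1-c1coc3cc(O)ccc3c1=O)OC(C)(C)CC2 | target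

## Step count and least certain steps

Total step count: 13. Longest linear sequence: 10 steps (steps 2, 3, 4, 5, 6, 7, 8, 11, 12, 13, from ethoxyacetylene 5). Step 1 and steps 9–10 are one- and two-step side branches.

Step 6 (key step). The electrocyclic opening of 13 may be too slow at temperatures that ynol ether 4 tolerates, because the vinylogous-ester conjugation lost on opening stabilises 13. The vinylketene 14 that does form may also be consumed by dimerisation or by acylating the product phenol faster than it is trapped by 4. The fallback makes the same vinylketene 14 by 1,4-dehydrochlorination instead of ring opening, so the same three bonds still form. It sets out from prenyl bromide 6. Ethyl acetoacetate is C-alkylated with 6 (NaOEt, EtOH) to racemic ethyl 2-acetyl-5-methylhex-4-enoate F1. Acid (Amberlyst-15, CH2Cl2) closes the dihydropyran to ethyl 2,6,6-trimethyl-5,6-dihydro-4H-pyran-3-carboxylate F2. Saponification (LiOH, aqueous THF) gives 2,6,6-trimethyl-5,6-dihydro-4H-pyran-3-carboxylic acid F3, and oxalyl chloride gives 2,6,6-trimethyl-5,6-dihydro-4H-pyran-3-carbonyl chloride F4. Slow addition of Et3N to F4 and 4 in toluene at room temperature removes HCl across the C2 methyl group and the acyl carbon and should give 14. Warming to 80 °C then carries the adduct 15 through 16 and 17, and the fallback comes back to the route at 18.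

Step 11. C-acylation of enamine 24 takes place at a carbon flanked by two ortho oxygen substituents. It may be outrun by N-acylation of the enamine (which returns the aldehyde as an amide by-product forms) or by self-condensation of aldehyde 20. The fallback forms the hindered centre with a one-carbon electrophile instead. It sets out from aldehyde 20. The aryllithium from 1-bromo-2,4-bis(methoxymethoxy)benzene (n-BuLi, then CeCl3) adds to 20 to give racemic 1-[2,4-bis(methoxymethoxy)phenyl]-2-[7-(benzyloxy)-5-methoxy-2,2-dimethyl-3,4-dihydro-2H-chromen-6-yl]ethan-1-ol F5. Dess–Martin periodinane oxidises it to the deoxybenzoin 1-[2,4-bis(methoxymethoxy)phenyl]-2-[7-(benzyloxy)-5-methoxy-2,2-dimethyl-3,4-dihydro-2H-chromen-6-yl]ethan-1-one F6. Methanolic HCl removes both methoxymethyl groups to give 2-[7-(benzyloxy)-5-methoxy-2,2-dimethyl-3,4-dihydro-2H-chromen-6-yl]-1-(2,4-dihydroxyphenyl)ethan-1-one F7. Formylation and ring closure with BF3·OEt2, DMF and MsCl then deliver 27, where the fallback rejoins the route.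

Step 3. Ketene 10 is generated in the presence of Et3N and its hydrochloride and may dimerise or be intercepted by the amine before ynol ether 8 captures it, so conversion of 8 could be poor. The fallback uses a ketene that is more electrophilic and is generated without amine. It sets out from 8. Dichloroketene (from trichloroacetyl chloride and activated Zn, Et2O) should add to 8 with the same regiochemistry to give 4,4-dichloro-3-ethoxy-2-(3-methylbut-2-en-1-yl)cyclobut-2-en-1-one F8. Reductive dechlorination with Zn, AcOH and TMEDA in EtOH then gives 11, where the route continues.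

Step 5. The acid needed to protonate the prenyl alkene may instead cleave or oligomerise the strained enol 12, or the tertiary cation may lose a proton to give isomeric alkenes before the weakly nucleophilic enol oxygen traps it. The fallback makes the O–CMe2 bond first and closes ring D by exchange at the vinylogous ester carbon. It sets out from 11. Mukaiyama hydration of the trisubstituted alkene (Co(acac)2, PhSiH3, O2, i-PrOH) gives 3-ethoxy-2-(3-hydroxy-3-methylbutyl)cyclobut-2-en-1-one F9. Pyridinium p-toluenesulfonate in toluene at 60 °C, with removal of ethanol, should close ring D by intramolecular addition–elimination. This gives 13 directly, where the fallback comes back to the route without passing through 12.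

## Further compounds

F1 | step 6 | racemic ethyl 2-acetyl-5-methylhex-4-enoate | CCOC(=O)C(CC=C(C)C)C(C)=O
F2 | step 6 | ethyl 2,6,6-trimethyl-5,6-dihydro-4H-pyran-3-carboxylate | CCOC(=O)C1=C(C)OC(C)(C)CC1
F3 | step 6 | 2,6,6-trimethyl-5,6-dihydro-4H-pyran-3-carboxylic acid | OC(=O)C1=C(C)OC(C)(C)CC1
F4 | step 6 | 2,6,6-trimethyl-5,6-dihydro-4H-pyran-3-carbonyl chloride | ClC(=O)C1=C(C)OC(C)(C)CC1
F5 | step 11 | racemic 1-[2,4-bis(methoxymethoxy)phenyl]-2-[7-(benzyloxy)-5-methoxy-2,2-dimethyl-3,4-dihydro-2H-chromen-6-yl]ethan-1-ol | OC(Cc1c(OC)c2CCC(C)(C)Oc2cc1OCc1ccccc1)c1ccc(OCOC)cc1OCOC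
F6 | step 11 | 1-[2,4-bis(methoxymethoxy)phenyl]-2-[7-(benzyloxy)-5-methoxy-2,2-dimethyl-3,4-dihydro-2H-chromen-6-yl]ethan-1-one | O=C(Cc1c(OC)c2CCC(C)(C)Oc2cc1OCc1ccccc1)c1ccc(OCOC)cc1OCOC
F7 | step 11 | 2-[7-(benzyloxy)-5-methoxy-2,2-dimethyl-3,4-dihydro-2H-chromen-6-yl]-1-(2,4-dihydroxyphenyl)ethan-1-one | O=C(Cc1c(OC)c2CCC(C)(C)Oc2cc1OCc1ccccc1)c1ccc(O)cc1O
F8 | step 3 | 4,4-dichloro-3-ethoxy-2-(3-methylbut-2-en-1-yl)cyclobut-2-en-1-one | CCOC1=C(CC=C(C)C)C(=O)C1(Cl)Cl
F9 | step 5 | 3-ethoxy-2-(3-hydroxy-3-methylbutyl)cyclobut-2-en-1-one | CCOC1=C(CCC(C)(C)O)C(=O)C1
A1 | alternative 1 | 4-allyl-5-methoxy-6-(3-methylbut-2-en-1-yl)benzene-1,3-diol | C=CCc1c(O)cc(O)c(CC=C(C)C)c1OC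
A2 | alternative 1 | 3-allyl-4-methoxy-6-methyl-5-(3-methylbut-2-en-1-yl)-2H-pyran-2-one | C=CCc1c(OC)c(CC=C(C)C)c(C)oc1=O
A3 | alternative 1 | triacetic acid lactone (4-hydroxy-6-methyl-2H-pyran-2-one) | Cc1cc(O)cc(=O)o1
A4 | alternative 2 | 7-(benzyloxy)-3-[5,7-bis(benzyloxy)-2,2-dimethyl-2H-chromen-6-yl]-4H-chromen-4-one | CC1(C)C=Cc2c(cc(OCc3ccccc3)c(-c3coc4cc(OCc5ccccc5)ccc4c3=O)c2OCc2ccccc2)O1
A5 | alternative 2 | 7-(benzyloxy)-3-[2,6-bis(benzyloxy)-4-[(2-methylbut-3-yn-2-yl)oxy]phenyl]-4H-chromen-4-one | C#CC(C)(C)Oc1cc(OCc2ccccc2)c(-c2coc3cc(OCc4ccccc4)ccc3c2=O)c(OCc2ccccc2)c1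
A6 | alternative 3 | 7-(benzyloxy)-3-[5,7-bis(benzyloxy)-2,2-dimethylchroman-6-yl]-4H-chromen-4-one | CC1(C)CCc2c(cc(OCc3ccccc3)c(-c3coc4cc(OCc5ccccc5)ccc4c3=O)c2OCc2ccccc2)O1
A7 | alternative 3 | 7-(benzyloxy)-3-[2,6-bis(benzyloxy)-3-[(dimethylamino)methyl]-4-hydroxyphenyl]-4H-chromen-4-one | CN(C)Cc1c(O)cc(OCc2ccccc2)c(-c2coc3cc(OCc4ccccc4)ccc3c2=O)c1OCc1ccccc1
A8 | alternative 3 | isobutene (2-methylprop-1-ene) | CC(C)=C
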